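**Strategy.** Everything rests on one disconnection: the C8–C11 bond of a donor–acceptor cyclopropane (C7, C8, C11) whose C8 acyloxy donor faces the C12 ester. The structural feature used is the trans γ-lactone ring (O–C6–C7–C11–C12) whose C7 also bears the oxygenated C8, a 1,4-dioxygenated C8–C7–C11–C12 array. In one operation, deacylation at the C8 oxygen triggers retro-aldol ring opening to the C8 aldehyde and the C6 hydroxyl lactonises onto C12, carrying the C6/C7 configuration of the precursor into the lactone. The precursor is a furan-derived cyclopropane with an ethyl ester (C11), a methyl oxalate (C8) and a vinyl carbinol (C6 on C7). The ten-membered ring is closed late at C4–C5.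

Key step: step 4

Remark (atom labels C1–C13 are those of the target's germacranolide skeleton): it is assumed that the (R,R)-configured bis(oxazoline) ligand delivers the (1R,5R,6R) cyclopropane, the mirror image of the series obtained with the (S,S) ligand; if the sense is opposite, the antipodal ligand is used and nothing else changes.

**Step 1**
Reactants: 1 methyl furan-2-carboxylate; 2 ethyl diazoacetate
Product: 3 6-ethyl 3-methyl (1R,5R,6R)-2-oxabicyclo[3.1.0]hex-3-ene-3,6-dicarboxylate
Conditions: Cu(OTf)2 (cat.), 2,2'-(propane-2,2-diyl)bis[(4R)-4-isopropyl-4,5-dihydrooxazole] (cat.), PhNHNH2 (cat.), CH2Cl2, 0 °C, slow addition of 2; recrystallisation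
Reagents that add atoms: none
Why: Copper-carbene cyclopropanation (Cu(OTf)2 reduced in situ to monovalent copper by phenylhydrazine) takes place at the unsubstituted, more electron-rich C4=C5 bond of the furoate with the ester exo, so the ligand-controlled face of attack sets all three cyclopropane stereocentres (the later C7, C8 and C11) at once, and crystallisation should raise the enantiomeric purity.

**Step 2**
Reactants: 3 6-ethyl 3-methyl (1R,5R,6R)-2-oxabicyclo[3.1.0]hex-3-ene-3,6-dicarboxylate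
Product: 4 ethyl (1R,2R,3R)-2-formyl-3-[(2-methoxy-2-oxoacetyl)oxy]cyclopropane-1-carboxylate
Conditions: O3, CH2Cl2, −78 °C; then Me2S, −78 °C to rt
Reagents that add atoms: ozone, [O-][O+]=O
Why: Ozonolysis with reductive work-up cleaves the only C=C bond, the electron-rich enol ether, turning one carbon into the formyl group on C7 and the other into the oxalyl carbonyl that stays on the C8 oxygen, without touching a stereocentre.

**Step 3**
Reactants: 4 ethyl (1R,2R,3R)-2-formyl-3-[(2-methoxy-2-oxoacetyl)oxy]cyclopropane-1-carboxylate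
Product: 5 ethyl (1R,2S,3R)-2-[(1R)-1-hydroxyprop-2-en-1-yl]-3-[(2-methoxy-2-oxoacetyl)oxy]cyclopropane-1-carboxylate
Conditions: CH2=CHI, CrCl2 (excess), NiCl2 (cat.), DMF, 0 °C to rt; used without delay
Reagents that add atoms: vinyl iodide, C=CI
Why: Nozaki–Hiyama–Kishi addition, in which the vinylchromium reagent formed through nickel catalysis adds only to the aldehyde (ester and oxalate are inert to it) and, in a Felkin–Anh sense, anti to the C7–C8 bond whose carbon carries the oxalate, which sets C6.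

**Step 4**
Reactants: 5 ethyl (1R,2S,3R)-2-[(1R)-1-hydroxyprop-2-en-1-yl]-3-[(2-methoxy-2-oxoacetyl)oxy]cyclopropane-1-carboxylate
Product: 8 (2R,3S)-2-ethenyl-5-oxooxolane-3-carbaldehyde, via cyclopropanol 6 (not isolated), via hydroxy aldehyde ester 7 (not isolated)
Conditions: Ba(OH)2·8H2O (0.55 equiv), MeOH, 0 °C
Reagents that add atoms: none
Why: Hydroxide (or the methoxide it generates) cleaves the activated oxalate at the C8 oxygen, and the cyclopropanolate so formed, a donor vicinal to the C12 ester acceptor, opens the strained ring by retro-aldol cleavage of C8–C11, giving the C8 aldehyde and an ester enolate that methanol protonates to the C11 methylene. The closest known reaction type is the base-induced ring opening and lactonisation of 2-acyloxycyclopropanecarboxylates obtained by cyclopropanation of furans. The lactone ring (O–C6–C7–C11–C12) then closes by 5-exo-trig attack of the C6 hydroxyl on the ethyl ester with loss of ethanol. No stereocentre is created: C6 and C7 keep their configuration because none of their bonds is broken, while C8 and C11 become non-stereogenic. The step needs cleavage of C8–C11 and not of C7–C8, which the substrate secures because only C11 carries the carbanion-stabilising ester, and it needs C7 to stay trans to the C6 vinyl group, which is secured because the trans aldehyde is also the more stable epimer and because β-elimination of the lactone oxygen from the aldehyde enolate is geometrically disfavoured (the C6–O bond lies close to the ring plane).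

**Step 5**
Reactants: 8 (2R,3S)-2-ethenyl-5-oxooxolane-3-carbaldehyde
Product: 9 (4S,5R)-4-(dimethoxymethyl)-5-ethenyloxolan-2-one
Conditions: HC(OMe)3, MeOH, PPTS (cat.), rt
Reagents that add atoms: trimethyl orthoformate, COC(OC)OC
Why: Acid-catalysed acetalisation with the orthoformate as water scavenger masks the only aldehyde so that the lactone can be enolised next, and C7 remains in its more stable trans arrangement.

**Step 6**
Reactants: 9 (4S,5R)-4-(dimethoxymethyl)-5-ethenyloxolan-2-one
Product: 10 (3R,4S,5R)-4-(dimethoxymethyl)-3-[(dimethylamino)methyl]-5-ethenyloxolan-2-one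
Conditions: LiN(iPr)2, THF, −78 °C; then CH2=NMe2+ I− (Eschenmoser's salt), −78 °C to rt
Reagents that add atoms: dimethyl(methylidene)ammonium iodide, C=[N+](C)C.[I-]
Why: Mannich reaction of the lithium lactone enolate with the iminium salt installs C13 as a dimethylaminomethyl group, a latent exocyclic methylene, the electrophile entering anti to the C7 substituent (new C11 centre, trans, erased in the last step).

**Step 7**
Reactants: 10 (3R,4S,5R)-4-(dimethoxymethyl)-3-[(dimethylamino)methyl]-5-ethenyloxolan-2-one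
Product: 11 (2R,3S,4R)-4-[(dimethylamino)methyl]-2-ethenyl-5-oxooxolane-3-carbaldehyde
Conditions: 1 M aq. HCl, THF, 0 °C to rt; then aq. NaHCO3; used crude
Reagents that add atoms: water, O
Why: Aqueous-acid hydrolysis of the dimethyl acetal, far more labile than the lactone, frees the C8 aldehyde while the amine sits protected as its ammonium salt, and no stereocentre is affected.

**Step 8**
Reactants: 12 3-methylbut-2-enal
Product: 13 tert-butyl(dimethyl){[(1E)-3-methylbuta-1,3-dien-1-yl]oxy}silane
Conditions: TBSOTf, Et3N, Et2O, 0 °C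
Reagents that add atoms: tert-butyldimethylsilyl triflate, CC(C)(C)[Si](C)(C)OS(=O)(=O)C(F)(F)F
Why: Soft enolisation, in which O-silylation of the enal and γ-deprotonation by triethylamine give the (1E)-silyl dienol ether.

**Step 9**
Reactants: 11 (2R,3S,4R)-4-[(dimethylamino)methyl]-2-ethenyl-5-oxooxolane-3-carbaldehyde; 13 tert-butyl(dimethyl){[(1E)-3-methylbuta-1,3-dien-1-yl]oxy}silane
Product: 14 (2E,5S)-5-[(2R,3R,4R)-4-[(dimethylamino)methyl]-2-ethenyl-5-oxooxolan-3-yl]-5-hydroxy-3-methylpent-2-enal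
Conditions: TfOH (1.0 equiv), CH2Cl2, −78 °C; then BF3·OEt2, 13 (excess), −78 °C; aq. NaHCO3
Reagents that add atoms: none
Why: Vinylogous Mukaiyama aldol reaction, in which the BF3-activated aldehyde (amine blocked as its triflate salt so that it cannot bind the Lewis acid) is attacked by the terminal γ-carbon of the dienol ether reacting through its s-trans conformer, which should give the E trisubstituted enal, while Felkin–Anh approach anti to the C7–C6 bond, past H7, sets C8 with the configuration of the target.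

**Step 10**
Reactants: 14 (2E,5S)-5-[(2R,3R,4R)-4-[(dimethylamino)methyl]-2-ethenyl-5-oxooxolan-3-yl]-5-hydroxy-3-methylpent-2-enal; 15 (2E)-2-methylbut-2-enoyl chloride
Product: 16 (1S,3E)-1-[(2R,3R,4R)-4-[(dimethylamino)methyl]-2-ethenyl-5-oxooxolan-3-yl]-3-methyl-5-oxopent-3-en-1-yl (2E)-2-methylbut-2-enoate
Conditions: pyridine, DMAP (cat.), CH2Cl2, 0 °C to rt
Reagents that add atoms: none
Why: DMAP-catalysed acylation of the secondary C8 alcohol takes place at oxygen with retention at C8 and leaves the E geometry of the tigloyl unit and of the enal unchanged.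

**Step 11**
Reactants: 16 (1S,3E)-1-[(2R,3R,4R)-4-[(dimethylamino)methyl]-2-ethenyl-5-oxooxolan-3-yl]-3-methyl-5-oxopent-3-en-1-yl (2E)-2-methylbut-2-enoate
Product: 17 (1S,3E)-1-[(2R,3R,4R)-4-[(dimethylamino)methyl]-2-ethenyl-5-oxooxolan-3-yl]-5-hydroxy-3-methyloct-3-en-6-yn-1-yl (2E)-2-methylbut-2-enoate (both epimers at the new carbinol, C2)
Conditions: CH3C≡CMgBr, THF, −78 °C; aq. NH4Cl
Reagents that add atoms: 1-propynylmagnesium bromide, CC#C[Mg]Br
Why: Grignard 1,2-addition, in which the alkynyl reagent attacks the aldehyde much faster than the lactone or the tiglate at −78 °C, and the configuration of the new carbinol is irrelevant because it is oxidised in the next step.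

**Step 12**
Reactants: 17 (1S,3E)-1-[(2R,3R,4R)-4-[(dimethylamino)methyl]-2-ethenyl-5-oxooxolan-3-yl]-5-hydroxy-3-methyloct-3-en-6-yn-1-yl (2E)-2-methylbut-2-enoate
Product: 18 (1S,3E)-1-[(2R,3R,4R)-4-[(dimethylamino)methyl]-2-ethenyl-5-oxooxolan-3-yl]-3-methyl-5-oxooct-3-en-6-yn-1-yl (2E)-2-methylbut-2-enoate
Conditions: MnO2, CH2Cl2, rt
Reagents that add atoms: none
Why: MnO2 oxidises only activated (allylic and propargylic) alcohols, so the doubly activated C2 carbinol should become the cross-conjugated ynone without change at the amine, the esters or the alkenes.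

**Step 13**
Reactants: 18 (1S,3E)-1-[(2R,3R,4R)-4-[(dimethylamino)methyl]-2-ethenyl-5-oxooxolan-3-yl]-3-methyl-5-oxooct-3-en-6-yn-1-yl (2E)-2-methylbut-2-enoate
Product: 19 (1S,3E,6Z)-1-[(2R,3R,4R)-4-[(dimethylamino)methyl]-2-ethenyl-5-oxooxolan-3-yl]-7-iodo-3-methyl-5-oxoocta-3,6-dien-1-yl (2E)-2-methylbut-2-enoate
Conditions: NaI, AcOH, rt, short reaction time
Reagents that add atoms: sodium iodide, [Na+].[I-]
Why: Hydroiodination of the ynone, in which iodide adds in conjugate fashion to C4 and the allenol intermediate is protonated at C3 anti to iodine, should give the Z-β-iodoenone under kinetic control, the β,β-disubstituted enone being a far poorer acceptor.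

**Step 14**
Reactants: 19 (1S,3E,6Z)-1-[(2R,3R,4R)-4-[(dimethylamino)methyl]-2-ethenyl-5-oxooxolan-3-yl]-7-iodo-3-methyl-5-oxoocta-3,6-dien-1-yl (2E)-2-methylbut-2-enoate
Product: 20 (1S,3E,6Z)-1-[(2S,3R,4R)-4-[(dimethylamino)methyl]-2-formyl-5-oxooxolan-3-yl]-7-iodo-3-methyl-5-oxoocta-3,6-dien-1-yl (2E)-2-methylbut-2-enoate
Conditions: OsO4 (cat.), NaIO4, 2,6-lutidine, dioxane/H2O, rt; used crude
Reagents that add atoms: sodium periodate, [Na+].[O-]I(=O)(=O)=O (oxygen delivered through OsO4, O=[Os](=O)(=O)=O)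
Why: Lemieux–Johnson cleavage, in which catalytic osmylation should select the monosubstituted, non-conjugated vinyl group over the three carbonyl-conjugated trisubstituted alkenes and periodate cleaves the diol to the C5 aldehyde with loss of formaldehyde, C6 keeping its spatial arrangement.

**Step 15**
Reactants: 20 (1S,3E,6Z)-1-[(2S,3R,4R)-4-[(dimethylamino)methyl]-2-formyl-5-oxooxolan-3-yl]-7-iodo-3-methyl-5-oxoocta-3,6-dien-1-yl (2E)-2-methylbut-2-enoate
Product: 21 (3R,3aR,4S,6E,10Z,11S,11aS)-3-[(dimethylamino)methyl]-11-hydroxy-6,10-dimethyl-2,8-dioxo-2,3,3a,4,5,8,11,11a-octahydrocyclodeca[b]furan-4-yl (2E)-2-methylbut-2-enoate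
Conditions: CrCl2 (excess), NiCl2 (cat.), degassed DMSO, high dilution with slow addition of 20, rt
Reagents that add atoms: none
Why: Intramolecular Nozaki–Hiyama–Kishi reaction, in which zerovalent nickel inserts into the C4–I bond with retention of the Z geometry, transmetalation gives a vinyl chromium species that adds only to the aldehyde and closes the ten-membered ring, and C5 is expected to be set by attack from the flank of the C7–C8 tether on the aldehyde rotamer that holds C5=O anti to the C6–O bond.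

**Step 16**
Reactants: 21 (3R,3aR,4S,6E,10Z,11S,11aS)-3-[(dimethylamino)methyl]-11-hydroxy-6,10-dimethyl-2,8-dioxo-2,3,3a,4,5,8,11,11a-octahydrocyclodeca[b]furan-4-yl (2E)-2-methylbut-2-enoate
Product: 23 molephantinin, via ammonium iodide 22 (not isolated)
Conditions: MeI, THF, rt; then sat. aq. NaHCO3, CH2Cl2, rt
Reagents that add atoms: none
Why: Exhaustive N-methylation followed by bicarbonate-induced elimination (E1cB, Hofmann type) of trimethylamine from the β-ammonium lactone should unveil the C11=C13 methylene under conditions mild enough for the tiglate, the dienone and the free C5 hydroxyl, erasing the C11 centre.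

**Compound list**

1 | methyl furan-2-carboxylate | COC(=O)c1ccco1 | starting material
2 | ethyl diazoacetate | CCOC(=O)C=[N+]=[N-] | starting material
3 | 6-ethyl 3-methyl (1R,5R,6R)-2-oxabicyclo[3.1.0]hex-3-ene-3,6-dicarboxylate | CCOC(=O)[C@H]1[C@@H]2OC(C(=O)OC)=C[C@H]12 | intermediate
4 | ethyl (1R,2R,3R)-2-formyl-3-[(2-methoxy-2-oxoacetyl)oxy]cyclopropane-1-carboxylate | CCOC(=O)[C@H]1[C@H](OC(=O)C(=O)OC)[C@@H]1C=O | intermediate
5 | ethyl (1R,2S,3R)-2-[(1R)-1-hydroxyprop-2-en-1-yl]-3-[(2-methoxy-2-oxoacetyl)oxy]cyclopropane-1-carboxylate | CCOC(=O)[C@H]1[C@H](OC(=O)C(=O)OC)[C@@H]1[C@H](O)C=C | intermediate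
6 | ethyl (1R,2S,3R)-3-hydroxy-2-[(1R)-1-hydroxyprop-2-en-1-yl]cyclopropane-1-carboxylate (as its barium alkoxide) | CCOC(=O)[C@H]1[C@H](O)[C@@H]1[C@H](O)C=C | intermediate
7 | ethyl (3S,4R)-3-formyl-4-hydroxyhex-5-enoate | CCOC(=O)C[C@H](C=O)[C@H](O)C=C | intermediate
8 | (2R,3S)-2-ethenyl-5-oxooxolane-3-carbaldehyde (trans-4-formyl-5-vinyl-γ-butyrolactone) | C1C(=O)O[C@H](C=C)[C@H]1C=O | intermediate
9 | (4S,5R)-4-(dimethoxymethyl)-5-ethenyloxolan-2-one | C1C(=O)O[C@H](C=C)[C@H]1C(OC)OC | intermediate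
10 | (3R,4S,5R)-4-(dimethoxymethyl)-3-[(dimethylamino)methyl]-5-ethenyloxolan-2-one | CN(C)C[C@@H]1C(=O)O[C@H](C=C)[C@H]1C(OC)OC | intermediate
11 | (2R,3S,4R)-4-[(dimethylamino)methyl]-2-ethenyl-5-oxooxolane-3-carbaldehyde | CN(C)C[C@@H]1C(=O)O[C@H](C=C)[C@H]1C=O | intermediate
12 | 3-methylbut-2-enal | CC(C)=CC=O | starting material
13 | tert-butyl(dimethyl){[(1E)-3-methylbuta-1,3-dien-1-yl]oxy}silane | C=C(C)/C=C/O[Si](C)(C)C(C)(C)C | intermediate
14 | (2E,5S)-5-[(2R,3R,4R)-4-[(dimethylamino)methyl]-2-ethenyl-5-oxooxolan-3-yl]-5-hydroxy-3-methylpent-2-enal | CN(C)C[C@@H]1C(=O)O[C@H](C=C)[C@H]1[C@@H](O)C/C(C)=C/C=O | intermediate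
15 | (2E)-2-methylbut-2-enoyl chloride (tigloyl chloride) | C/C=C(\C)C(Cl)=O | starting material
16 | (1S,3E)-1-[(2R,3R,4R)-4-[(dimethylamino)methyl]-2-ethenyl-5-oxooxolan-3-yl]-3-methyl-5-oxopent-3-en-1-yl (2E)-2-methylbut-2-enoate | CN(C)C[C@@H]1C(=O)O[C@H](C=C)[C@H]1[C@@H](OC(=O)/C(C)=C/C)C/C(C)=C/C=O | intermediate
17 | (1S,3E)-1-[(2R,3R,4R)-4-[(dimethylamino)methyl]-2-ethenyl-5-oxooxolan-3-yl]-5-hydroxy-3-methyloct-3-en-6-yn-1-yl (2E)-2-methylbut-2-enoate, both epimers at the propargylic carbinol | CN(C)C[C@@H]1C(=O)O[C@H](C=C)[C@H]1[C@@H](OC(=O)/C(C)=C/C)C/C(C)=C/C(O)C#CC | intermediate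
18 | (1S,3E)-1-[(2R,3R,4R)-4-[(dimethylamino)methyl]-2-ethenyl-5-oxooxolan-3-yl]-3-methyl-5-oxooct-3-en-6-yn-1-yl (2E)-2-methylbut-2-enoate | CN(C)C[C@@H]1C(=O)O[C@H](C=C)[C@H]1[C@@H](OC(=O)/C(C)=C/C)C/C(C)=C/C(=O)C#CC | intermediate
19 | (1S,3E,6Z)-1-[(2R,3R,4R)-4-[(dimethylamino)methyl]-2-ethenyl-5-oxooxolan-3-yl]-7-iodo-3-methyl-5-oxoocta-3,6-dien-1-yl (2E)-2-methylbut-2-enoate | CN(C)C[C@@H]1C(=O)O[C@H](C=C)[C@H]1[C@@H](OC(=O)/C(C)=C/C)C/C(C)=C/C(=O)/C=C(/C)I | intermediate
20 | (1S,3E,6Z)-1-[(2S,3R,4R)-4-[(dimethylamino)methyl]-2-formyl-5-oxooxolan-3-yl]-7-iodo-3-methyl-5-oxoocta-3,6-dien-1-yl (2E)-2-methylbut-2-enoate | CN(C)C[C@@H]1C(=O)O[C@H](C=O)[C@H]1[C@@H](OC(=O)/C(C)=C/C)C/C(C)=C/C(=O)/C=C(/C)I | intermediate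
21 | (3R,3aR,4S,6E,10Z,11S,11aS)-3-[(dimethylamino)methyl]-11-hydroxy-6,10-dimethyl-2,8-dioxo-2,3,3a,4,5,8,11,11a-octahydrocyclodeca[b]furan-4-yl (2E)-2-methylbut-2-enoate (the C13 dimethylamine adduct of the target, 11R) | CN(C)C[C@@H]1C(=O)O[C@H]2[C@H]1[C@@H](OC(=O)/C(C)=C/C)C/C(C)=C/C(=O)/C=C(/C)[C@@H]2O | intermediate
22 | N-methyl quaternary ammonium iodide of 21 (trimethylammoniomethyl group on C11) | C[N+](C)(C)C[C@@H]1C(=O)O[C@H]2[C@H]1[C@@H](OC(=O)/C(C)=C/C)C/C(C)=C/C(=O)/C=C(/C)[C@@H]2O.[I-] | intermediate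
23 | molephantinin, (3aR,4S,6E,10Z,11S,11aS)-11-hydroxy-6,10-dimethyl-3-methylidene-2,8-dioxo-2,3,3a,4,5,8,11,11a-octahydrocyclodeca[b]furan-4-yl (2E)-2-methylbut-2-enoate | C=C1C(=O)O[C@H]2[C@H]1[C@@H](OC(=O)/C(C)=C/C)C/C(C)=C/C(=O)/C=C(/C)[C@@H]2O | target

**Step count.** Total: 16 steps (15 in the main line plus 1 for the dienol ether 13). Longest linear sequence: 15 steps (steps 1–7 and 9–16).

**Steps most likely to fail**

1. Step 15. The closure of the ten-membered ring may lose out to intermolecular coupling or protodeiodination, and the facial selectivity at C5 is decided by the conformation of the closing ring, so it may be poor or favour the C5 epimer. Fallback: setting out from 20, the closure is run as in step 15 and the alcohol that predominates, the C5-epimeric macrocycle F1, is inverted instead of being made directly. A Mitsunobu reaction with chloroacetic acid (PPh3, DIAD, toluene, 0 °C) should give the inverted C5 chloroacetate F2, and brief treatment with K2CO3 (cat.) in MeOH at 0 °C cleaves this very labile ester in the presence of the tiglate, so that the sequence comes back to the route at 21. Any 21 formed directly is combined with this material.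

2. Step 9. The facial selectivity at C8 may be low, because both ring carbons flanking C7 now carry a substituent; erosion of the E geometry or attack through the α-carbon of the dienol ether would also be seen here. Fallback: setting out from 11 (with 13), the aldol is run as in step 9 and the C8 epimers are separated. The unwanted epimer, the (5R)-hydroxy enal F3, is esterified with tiglic acid under Mitsunobu conditions (PPh3, DIAD, THF, 0 °C), which inverts C8 and installs the ester in one operation, so that it comes back to the route at 16.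

3. Step 14. Osmylation may not stay on the vinyl group (competing oxidation of the tiglate, of the dienone or at the amine), and the α-acyloxy aldehyde may suffer under prolonged oxidation. Fallback: the terminal alkene is cleaved while it is the only alkene, setting out from 10. Ozonolysis of its trifluoroacetate salt (O3, TFA, CH2Cl2/MeOH, −78 °C) with NaBH4 work-up should give the primary alcohol F4, which is silylated (iPr3SiCl, imidazole, DMF) to the silyl ether F5. The operations of steps 7 and 9–13 are then repeated on this series, giving in turn the aldehyde F6, the hydroxy enal F7, the tiglate F8, the propargylic alcohol F9, the ynone F10 and the iodoenone F11. Desilylation with HF·pyridine in THF gives the primary alcohol F12, and Dess–Martin oxidation comes back to the route at 20.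

**Further compounds**

F1 | step 15 | C5 epimer of 21, (3R,3aR,4S,6E,10Z,11R,11aS)-3-[(dimethylamino)methyl]-11-hydroxy-6,10-dimethyl-2,8-dioxo-2,3,3a,4,5,8,11,11a-octahydrocyclodeca[b]furan-4-yl (2E)-2-methylbut-2-enoate | CN(C)C[C@@H]1C(=O)O[C@H]2[C@H]1[C@@H](OC(=O)/C(C)=C/C)C/C(C)=C/C(=O)/C=C(/C)[C@H]2O
F2 | step 15 | C5 chloroacetate of 21, (3R,3aR,4S,6E,10Z,11S,11aS)-11-[(chloroacetyl)oxy]-3-[(dimethylamino)methyl]-6,10-dimethyl-2,8-dioxo-2,3,3a,4,5,8,11,11a-octahydrocyclodeca[b]furan-4-yl (2E)-2-methylbut-2-enoate | CN(C)C[C@@H]1C(=O)O[C@H]2[C@H]1[C@@H](OC(=O)/C(C)=C/C)C/C(C)=C/C(=O)/C=C(/C)[C@@H]2OC(=O)CCl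
F3 | step 9 | C8 epimer of 14, (2E,5R)-5-[(2R,3R,4R)-4-[(dimethylamino)methyl]-2-ethenyl-5-oxooxolan-3-yl]-5-hydroxy-3-methylpent-2-enal | CN(C)C[C@@H]1C(=O)O[C@H](C=C)[C@H]1[C@H](O)C/C(C)=C/C=O
F4 | step 14 | (3R,4S,5S)-4-(dimethoxymethyl)-3-[(dimethylamino)methyl]-5-(hydroxymethyl)oxolan-2-one | CN(C)C[C@@H]1C(=O)O[C@H](CO)[C@H]1C(OC)OC
F5 | step 14 | (3R,4S,5S)-4-(dimethoxymethyl)-3-[(dimethylamino)methyl]-5-{[(triisopropylsilyl)oxy]methyl}oxolan-2-one | CN(C)C[C@@H]1C(=O)O[C@H](CO[Si](C(C)C)(C(C)C)C(C)C)[C@H]1C(OC)OC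
F6 | step 14 | (2S,3S,4R)-4-[(dimethylamino)methyl]-5-oxo-2-{[(triisopropylsilyl)oxy]methyl}oxolane-3-carbaldehyde | CN(C)C[C@@H]1C(=O)O[C@H](CO[Si](C(C)C)(C(C)C)C(C)C)[C@H]1C=O
F7 | step 14 | (2E,5S)-5-[(2S,3R,4R)-4-[(dimethylamino)methyl]-5-oxo-2-{[(triisopropylsilyl)oxy]methyl}oxolan-3-yl]-5-hydroxy-3-methylpent-2-enal | CN(C)C[C@@H]1C(=O)O[C@H](CO[Si](C(C)C)(C(C)C)C(C)C)[C@H]1[C@@H](O)C/C(C)=C/C=O
F8 | step 14 | analogue of 16 with CH2OSi(iPr)3 in place of the vinyl group on C6 | CN(C)C[C@@H]1C(=O)O[C@H](CO[Si](C(C)C)(C(C)C)C(C)C)[C@H]1[C@@H](OC(=O)/C(C)=C/C)C/C(C)=C/C=O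
F9 | step 14 | analogue of 17 with CH2OSi(iPr)3 in place of the vinyl group on C6 (both carbinol epimers) | CN(C)C[C@@H]1C(=O)O[C@H](CO[Si](C(C)C)(C(C)C)C(C)C)[C@H]1[C@@H](OC(=O)/C(C)=C/C)C/C(C)=C/C(O)C#CC
F10 | step 14 | analogue of 18 with CH2OSi(iPr)3 in place of the vinyl group on C6 | CN(C)C[C@@H]1C(=O)O[C@H](CO[Si](C(C)C)(C(C)C)C(C)C)[C@H]1[C@@H](OC(=O)/C(C)=C/C)C/C(C)=C/C(=O)C#CC
F11 | step 14 | analogue of 19 with CH2OSi(iPr)3 in place of the vinyl group on C6 | CN(C)C[C@@H]1C(=O)O[C@H](CO[Si](C(C)C)(C(C)C)C(C)C)[C@H]1[C@@H](OC(=O)/C(C)=C/C)C/C(C)=C/C(=O)/C=C(/C)I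
F12 | step 14 | analogue of 19 with CH2OH in place of the vinyl group on C6, (1S,3E,6Z)-1-[(2S,3R,4R)-4-[(dimethylamino)methyl]-2-(hydroxymethyl)-5-oxooxolan-3-yl]-7-iodo-3-methyl-5-oxoocta-3,6-dien-1-yl (2E)-2-methylbut-2-enoate | CN(C)C[C@@H]1C(=O)O[C@H](CO)[C@H]1[C@@H](OC(=O)/C(C)=C/C)C/C(C)=C/C(=O)/C=C(/C)I
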